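Numbering: decalin C1–C10 as in drimanes, C11 is the CH2 on C9. The peroxide chain is C1'–C7' (C1' ester carbon, C3' and C6' dioxane carbons, C7' the CH2 bonded to C11).
Cuts, in order: C11–C7' (Wittig reaction, then diimide), the dioxane bonds C3'–O and C6'–O, C9–C11, and last C1–C10 together with C4–C5.
Enabling feature: ring A (C1–C2–C3–C4–C5–C10) is a cyclohexane built on the C5–C10 bond of a ring B whose C8 and C10 methyls flank C9. Ring B is therefore 2,6-dimethyl-1,4-benzoquinone and ring A a [4+2] diene, with the C4 gem-dimethyl carried as a spirocyclopropane so that the diene can reach s-cis.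
Forward: ring A closes on the quinone, C5 is epimerised through the C6 carbonyl, C6=O is deleted, the cyclopropane is hydrogenolysed, and C9=O becomes C9H–C11. The 1,2-dioxane ring is closed separately and the halves are joined last.
Stereochemistry: C10 comes from the chiral catalyst, and C5 and C9 are relayed from C10. C2'/C3' come from crotylboration (C3' inverted on ring closure) and C6' from asymmetric epoxidation (inverted by H2O2).

Key step: step 2

Assumption: the (S)-prolinol-derived oxazaborolidinium salt is taken to expose the face of the bound C5=C10 bond that gives the (10R) adduct. If the sense is opposite, its (R)-antipode is used and nothing else changes.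

Step 1
Reactants: 1 cyclopropyltriphenylphosphonium bromide; 2 acrolein
Product: 4 allylidenecyclopropane, via cyclopropylidenetriphenylphosphorane 3 (not isolated)
Conditions: KN(SiMe3)2, THF, 0 °C; then 2, −78 °C → rt; co-distillation
Reagents that add atoms: none
Why: Wittig olefination, in which the non-stabilised ylide adds 1,2 to the aldehyde faster than 1,4 and loss of Ph3PO gives the volatile diene; no stereocentre is formed.

Step 2
Reactants: 4 allylidenecyclopropane; 5 2,6-dimethyl-1,4-benzoquinone
Product: 6 (4a'R,8a'S)-4a',6'-dimethyl-4a',8a'-dihydro-4'H-spiro[cyclopropane-1,1'-naphthalene]-5',8'-dione (cis-fused; drimane numbering 5S,10R)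
Conditions: (S)-3,3-diphenyl-1-(2-methylphenyl)tetrahydro-1H,3H-pyrrolo[1,2-c][1,3,2]oxazaborole·HN(SO2CF3)2 (20 mol %), CH2Cl2, −78 → −40 °C
Reagents that add atoms: none
Why: The protonated oxazaborolidine binds the C6 carbonyl oxygen of 5 (the only one flanked by two C–H groups, the C9 oxygen being screened by both methyls) and lowers the LUMO of the C5=C10 bond, which then undergoes a concerted, asynchronous, suprafacial [4π+2π] Diels–Alder cycloaddition with s-cis 4. The closest known reaction type is the chiral oxazaborolidinium-cation-catalysed Diels–Alder reaction of methyl-substituted 1,4-benzoquinones with 1-substituted dienes. Ring A (C1–C2–C3–C4–C5–C10) closes as a six-membered ring by cycloaddition, C1–C10 running ahead of C4–C5. C10 is set by the catalyst, whose aryl group covers one face of the bound enedione, C5 follows from suprafacial addition (H5 cis to the C10 methyl, corrected in step 3), and C4 is no stereocentre because the cyclopropane is symmetric, so endo/exo plays no role. Regiochemistry needs the unsubstituted diene terminus C1 (largest HOMO coefficient) to meet C10, the β-carbon of the activated C6 enone, which coordination at O6 secures; the two C=C bonds of 5 are homotopic, so site and face selection are one event, and the adduct, no longer a quinone and now next to a quaternary carbon, should not react twice. The tied-back cyclopropane CH2 groups remove the inside-methyl clash that keeps 4-methylpenta-1,3-diene out of s-cis, which is why the gem-dimethyl group travels in this masked form.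

Step 3
Reactants: 6 cis-fused adduct
Product: 7 (4a'R,8a'R)-4a',6'-dimethyl-4a',8a'-dihydro-4'H-spiro[cyclopropane-1,1'-naphthalene]-5',8'-dione (trans-fused; 5R,10R)
Conditions: DBU (10 mol %), CH2Cl2, rt
Reagents that add atoms: none
Why: Base-mediated epimerisation through the C5 enolate of the C6 ketone (C10 is quaternary, so no aromatisation) should favour the trans isomer with H5 anti to the C10 methyl, because with C6–C9 all sp2 that axial methyl has no syn-axial hydrogen in ring B; C5 is thus relayed from C10.

Step 4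
Reactants: 7 trans-fused enedione
Product: 8 (4a'R,6'S,8a'R)-4a',6'-dimethyl-4a',6',7',8a'-tetrahydro-4'H-spiro[cyclopropane-1,1'-naphthalene]-5',8'-dione
Conditions: Zn dust, AcOH, rt
Reagents that add atoms: none
Why: Zn/AcOH reduction of an ene-1,4-dione is selective for the doubly activated C7=C8 bond over C2=C3 and the cyclopropane, and C8 settles as the equatorial methyl epimer by enolisation (it is erased again in step 8).

Step 5
Reactants: 8 trans-fused dione
Product: 9 8'-(4-methylbenzenesulfonyl)hydrazone of 8 (hydrazone at C6)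
Conditions: TsNHNH2, EtOH, 40 °C
Reagents that add atoms: p-toluenesulfonyl hydrazide, Cc1ccc(cc1)S(=O)(=O)NN
Why: Hydrazone condensation is site-selective because C9=O lies between the quaternary C10 and the methyl-bearing C8, whereas C6=O has a CH2 neighbour.

Step 6
Reactants: 9 C6 tosylhydrazone
Product: 11 (4a'R,6'S,8a'R)-4a',6'-dimethyl-4',4a',6',7',8',8a'-hexahydro-5'H-spiro[cyclopropane-1,1'-naphthalen]-5'-one, via N-boryl tosylhydrazine 10 (not isolated)
Conditions: catecholborane, CHCl3, −10 °C; then NaOAc·3H2O, reflux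
Reagents that add atoms: none
Why: Hydroboration of C=N followed by acetate-triggered loss of sulfinate and N2 (tosylhydrazone deoxygenation, a mild relative of the Wolff–Kishner reduction) turns C6 into CH2 without a base able to touch C5, and so removes the activating carbonyl.

Step 7
Reactants: 11 spirocyclopropyl ketone
Product: 12 (2S,4aR,8aR)-2,5,5,8a-tetramethyloctahydronaphthalen-1(2H)-one
Conditions: H2 (3 atm), PtO2, AcOH, rt
Reagents that add atoms: none
Why: Heterogeneous hydrogenation saturates C2=C3 first and then hydrogenolyses the least hindered CH2–CH2 bond of the now isolated spirocyclopropane (the classical unmasking of a gem-dimethyl group), while the doubly flanked C9 ketone resists and any carbinol formed is re-oxidised in step 8.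

Step 8
Reactants: 12 saturated ketone
Product: 13 (4aR,8aR)-2,5,5,8a-tetramethyl-4a,5,6,7,8,8a-hexahydronaphthalen-1(4H)-one
Conditions: 2-iodoxybenzoic acid, DMSO/fluorobenzene, 75 °C
Reagents that add atoms: none
Why: Dehydrogenation of the ketone by 2-iodoxybenzoic acid via its enol can only run towards C8–C7 because C10 is quaternary, which restores the C7=C8 bond with its methyl group.

Step 9
Reactants: 13 enone
Product: 15 (4aR,8aR)-4,4,7,8a-tetramethyl-8-methylidene-1,2,3,4,4a,5,8,8a-octahydronaphthalene (ent-drima-7,9(11)-diene), via β-hydroxysilane 14 (not isolated)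
Conditions: Me3SiCH2Li, THF, −78 → 0 °C; aqueous work-up; crude carbinol, KH, THF, rt
Reagents that add atoms: (trimethylsilyl)methyllithium, [Li]C[Si](C)(C)C
Why: Peterson olefination, in which the small reagent adds 1,2 to the hindered enone from the face opposite the axial C10 methyl and basic syn-elimination of KOSiMe3 gives the exocyclic C9=C11 bond without isomerising the diene.

Step 10
Reactants: 15 diene
Product: 17 [(1R,4aR,8aR)-2,5,5,8a-tetramethyl-1,4,4a,5,6,7,8,8a-octahydronaphthalen-1-yl]methanol (ent-drimenol), via B-alkyl-9-BBN adduct 16 (not isolated)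
Conditions: 9-borabicyclo[3.3.1]nonane, THF, 0 °C → rt; then NaOH, H2O2
Reagents that add atoms: hydrogen peroxide, OO
Why: Hydroboration–oxidation, in which the bulky borane attacks only the 1,1-disubstituted C9=C11 bond (boron on C11) from the face opposite the axial C10 methyl, so H9 enters anti to that methyl and C11 ends equatorial; C9 is relayed from C10.

Step 11
Reactants: 17 ent-drimenol
Product: 18 (1R,4aR,8aR)-1-(iodomethyl)-2,5,5,8a-tetramethyl-1,4,4a,5,6,7,8,8a-octahydronaphthalene
Conditions: I2, PPh3, imidazole, CH2Cl2, 0 °C → rt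
Reagents that add atoms: iodine, II
Why: Appel-type iodination of a primary alcohol runs by SN2 at C11 and touches no stereocentre.

Step 12
Reactants: 18 iodide
Product: 19 {[(1R,4aR,8aR)-2,5,5,8a-tetramethyl-1,4,4a,5,6,7,8,8a-octahydronaphthalen-1-yl]methyl}triphenylphosphonium iodide
Conditions: PPh3, MeCN, reflux
Reagents that add atoms: triphenylphosphine, c1ccccc1P(c1ccccc1)c1ccccc1
Why: SN2 quaternisation of the phosphine by the primary iodide is slowed by β-branching but has no competing pathway in a polar solvent at reflux.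

Step 13
Reactants: 20 geranyl acetate
Product: 22 (2E)-3-methyl-6-oxohex-2-en-1-yl acetate, via ozonide 21 (not isolated)
Conditions: O3 (1 equiv), CH2Cl2/pyridine, −78 °C; then Me2S
Reagents that add atoms: ozone, [O-][O+]=O
Why: Ozonolysis with one equivalent of ozone is site-selective for the electron-rich terminal trisubstituted alkene over the one deactivated by the allylic acetate.

Step 14
Reactants: 22 aldehyde; 23 cis-2-butene
Product: 26 (2E,6R,7R)-6-hydroxy-3,7-dimethylnona-2,8-dien-1-yl acetate, via (Z)-crotyldiisopinocampheylborane 24 (not isolated), via borinate 25 (not isolated)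
Conditions: 23, n-BuLi, KOt-Bu, THF, −78 → −45 °C; (−)-B-methoxydiisopinocampheylborane, −78 °C; BF3·OEt2; 22, −78 °C; NaBO3·4H2O, THF/H2O, rt
Reagents that add atoms: none
Why: Brown crotylboration through a closed chair transition state, the Z geometry giving the 2',3'-syn relationship and the isopinocampheyl groups derived from (+)-α-pinene the (R) carbinol at C3'; the perborate work-up spares the acetate.

Step 15
Reactants: 26 homoallylic alcohol
Product: 27 (2E,6R,7R)-6-(methanesulfonyloxy)-3,7-dimethylnona-2,8-dien-1-yl acetate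
Conditions: MsCl, Et3N, CH2Cl2, 0 °C
Reagents that add atoms: methanesulfonyl chloride, CS(=O)(=O)Cl
Why: Sulfonylation of the only free hydroxyl, with retention at C3', installs the leaving group for step 19.

Step 16
Reactants: 27 mesylate acetate
Product: 28 (3R,4R,7E)-9-hydroxy-3,7-dimethylnona-1,7-dien-4-yl methanesulfonate
Conditions: K2CO3 (cat.), MeOH, rt
Reagents that add atoms: none
Why: Base-catalysed transesterification removes the primary allylic acetate under conditions to which a secondary mesylate is inert.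

Step 17
Reactants: 28 allylic alcohol
Product: 29 (3R,4R)-1-[(2S,3S)-3-(hydroxymethyl)-2-methyloxiran-2-yl]-4-methylhex-5-en-3-yl methanesulfonate
Conditions: Ti(OiPr)4 (10 mol %), L-(+)-diethyl tartrate (12 mol %), t-BuOOH, 4 Å MS, CH2Cl2, −20 °C
Reagents that add atoms: tert-butyl hydroperoxide, CC(C)(C)OO
Why: Sharpless asymmetric epoxidation is confined to the allylic alcohol (the vinyl group is untouched), and L-(+)-tartrate delivers oxygen to the face of the (E)-alkene that gives the (2S,3S)-epoxy alcohol, so C6' and C7' are set by reagent control.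

Step 18
Reactants: 29 epoxy alcohol
Product: 30 (3R,4R,7R,8S)-7-hydroperoxy-8,9-dihydroxy-3,7-dimethylnon-1-en-4-yl methanesulfonate
Conditions: anhydrous H2O2 in Et2O, H3PMo12O40 (cat.), rt
Reagents that add atoms: hydrogen peroxide, OO
Why: Acid-catalysed perhydrolysis of a trisubstituted 2,3-epoxy alcohol opens the oxirane at the tertiary carbon C6', which bears positive charge best, by backside attack of H2O2, so C6' is inverted to the configuration of the target.

Step 19
Reactants: 30 hydroperoxy mesylate
Product: 31 (1S)-1-{(3R,6S)-6-[(2R)-but-3-en-2-yl]-3-methyl-1,2-dioxan-3-yl}ethane-1,2-diol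
Conditions: KOt-Bu (1.0 equiv), 18-crown-6, THF, 0 °C
Reagents that add atoms: none
Why: Intramolecular SN2 alkylation of a hydroperoxide (6-exo-tet), in which one equivalent of base deprotonates only the far more acidic OOH and its α-effect oxygen displaces the mesylate; this inverts C3' from syn to the required anti relationship to C2', and no carbonyl group is present to trigger β-elimination.

Step 20
Reactants: 31 vinyl dioxane diol
Product: 33 (2S)-2-{(3S,6R)-6-[(1S)-1,2-dihydroxyethyl]-6-methyl-1,2-dioxan-3-yl}propanal, via ozonide 32 (not isolated)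
Conditions: O3, CH2Cl2, −78 °C; then Me2S
Reagents that add atoms: ozone, [O-][O+]=O
Why: Ozonolysis cleaves the only alkene, dialkyl peroxides and diols being inert to ozone and to Me2S.

Step 21
Reactants: 33 aldehyde
Product: 34 (2S)-2-{(3S,6R)-6-[(1S)-1,2-dihydroxyethyl]-6-methyl-1,2-dioxan-3-yl}propanoic acid
Conditions: NaClO2, NaH2PO4, 2-methyl-2-butene, t-BuOH/H2O, 0 °C
Reagents that add atoms: sodium chlorite, [Na+].[O-]Cl=O
Why: Pinnick oxidation works in weakly acidic buffer, where C2' does not epimerise and the β-peroxide does not eliminate.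

Step 22
Reactants: 34 acid
Product: 35 methyl (2S)-2-{(3S,6R)-6-[(1S)-1,2-dihydroxyethyl]-6-methyl-1,2-dioxan-3-yl}propanoate
Conditions: Me3SiCHN2, toluene/MeOH, 0 °C
Reagents that add atoms: (trimethylsilyl)diazomethane, C[Si](C)(C)C=[N+]=[N-]
Why: Esterification by a diazoalkane is neutral and touches no stereocentre.

Step 23
Reactants: 35 ester diol
Product: 36 methyl (2S)-2-[(3S,6R)-6-formyl-6-methyl-1,2-dioxan-3-yl]propanoate
Conditions: NaIO4, THF/H2O (pH 7), 0 °C
Reagents that add atoms: none
Why: Periodate glycol cleavage excises the auxiliary carbon and the C7' carbinol centre and leaves C7' as a non-enolisable aldehyde on the quaternary C6'.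

Step 24
Reactants: 19 phosphonium iodide; 36 dioxane aldehyde
Product: 38 methyl (2S)-2-[(3S,6R)-6-methyl-6-{(Z)-2-[(1R,4aR,8aR)-2,5,5,8a-tetramethyl-1,4,4a,5,6,7,8,8a-octahydronaphthalen-1-yl]ethenyl}-1,2-dioxan-3-yl]propanoate, via ylide 37 (not isolated)
Conditions: 19, KN(SiMe3)2, THF, −78 → 0 °C; then 36, −78 °C → rt
Reagents that add atoms: none
Why: Wittig olefination, in which the non-stabilised ylide (its conjugate acid is far more acidic than the ester α-CH) adds to the aldehyde at low temperature without deprotonating C2' and gives mainly the (Z)-alkene, whose geometry is irrelevant.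

Step 25
Reactants: 38 (Z)-alkene
Product: 39 methyl (2S)-2-[(3S,6S)-6-methyl-6-{2-[(1R,4aR,8aR)-2,5,5,8a-tetramethyl-1,4,4a,5,6,7,8,8a-octahydronaphthalen-1-yl]ethyl}-1,2-dioxan-3-yl]propanoate (target)
Conditions: KO2CN=NCO2K, AcOH, MeOH/CH2Cl2, 0 °C → rt, repeated charges
Reagents that add atoms: none
Why: Diimide transfers H2 concertedly to the strained 1,2-disubstituted alkene faster than to the hindered trisubstituted C7=C8 bond and, unlike metal-catalysed hydrogenation, leaves the O–O bond intact.

Compound list
1 | cyclopropyltriphenylphosphonium bromide | [Br-].C1CC1[P+](c1ccccc1)(c1ccccc1)c1ccccc1 | starting material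
2 | acrolein | C=CC=O | starting material
3 | cyclopropylidenetriphenylphosphorane | C1CC1=P(c1ccccc1)(c1ccccc1)c1ccccc1 | intermediate
4 | allylidenecyclopropane | C=CC=C1CC1 | intermediate
5 | 2,6-dimethyl-1,4-benzoquinone | CC1=CC(=O)C=C(C)C1=O | starting material
6 | cis-fused Diels–Alder adduct (5S,10R) | O=C1C(C)=CC(=O)[C@H]2C3(CC3)C=CC[C@@]12C | intermediate
7 | trans-fused enedione (5R,10R) | O=C1C(C)=CC(=O)[C@@H]2C3(CC3)C=CC[C@@]12C | intermediate
8 | trans-fused 6,9-dione, equatorial C8 methyl | O=C1[C@@H](C)CC(=O)[C@@H]2C3(CC3)C=CC[C@@]12C | intermediate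
9 | C6 tosylhydrazone of 8 | O=C1[C@@H](C)CC(=NNS(=O)(=O)c3ccc(C)cc3)[C@@H]2C4(CC4)C=CC[C@@]12C | intermediate
10 | N-(1,3,2-benzodioxaborol-2-yl) tosylhydrazine (C6 epimers) | O=C1[C@@H](C)CC(N(NS(=O)(=O)c3ccc(C)cc3)B3Oc4ccccc4O3)[C@@H]2C4(CC4)C=CC[C@@]12C | intermediate
11 | C6-deoxygenated spirocyclopropyl ketone | O=C1[C@@H](C)CC[C@@H]2C3(CC3)C=CC[C@@]12C | intermediate
12 | (2S,4aR,8aR)-2,5,5,8a-tetramethyloctahydronaphthalen-1(2H)-one | O=C1[C@@H](C)CC[C@@H]2C(C)(C)CCC[C@@]12C | intermediate
13 | (4aR,8aR)-2,5,5,8a-tetramethyl-4a,5,6,7,8,8a-hexahydronaphthalen-1(4H)-one | O=C1C(C)=CC[C@@H]2C(C)(C)CCC[C@@]12C | intermediate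
14 | (1R,4aR,8aR)-2,5,5,8a-tetramethyl-1-[(trimethylsilyl)methyl]-1,4,4a,5,6,7,8,8a-octahydronaphthalen-1-ol | C[Si](C)(C)C[C@@]1(O)C(C)=CC[C@@H]2C(C)(C)CCC[C@@]12C | intermediate
15 | ent-drima-7,9(11)-diene | C=C1C(C)=CC[C@@H]2C(C)(C)CCC[C@@]12C | intermediate
16 | B-(ent-drimenyl)-9-borabicyclo[3.3.1]nonane | C([C@@H]1C(C)=CC[C@@H]2C(C)(C)CCC[C@@]12C)B1C2CCCC1CCC2 | intermediate
17 | ent-drimenol | OC[C@@H]1C(C)=CC[C@@H]2C(C)(C)CCC[C@@]12C | intermediate
18 | ent-drimenyl iodide | IC[C@@H]1C(C)=CC[C@@H]2C(C)(C)CCC[C@@]12C | intermediate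
19 | ent-drimenyltriphenylphosphonium iodide | [I-].C([C@@H]1C(C)=CC[C@@H]2C(C)(C)CCC[C@@]12C)[P+](c1ccccc1)(c1ccccc1)c1ccccc1 | intermediate
20 | geranyl acetate | CC(C)=CCC/C(C)=C/COC(C)=O | starting material
21 | ozonide of the 6,7-alkene of 20 | CC1(C)OOC(CC/C(C)=C/COC(C)=O)O1 | intermediate
22 | (2E)-3-methyl-6-oxohex-2-en-1-yl acetate | O=CCC/C(C)=C/COC(C)=O | intermediate
23 | cis-2-butene | C/C=C\C | starting material
24 | (Z)-crotyldiisopinocampheylborane | C/C=C\CB([C@@H]1C[C@@H]2C[C@H]([C@H]1C)C2(C)C)[C@@H]1C[C@@H]2C[C@H]([C@H]1C)C2(C)C | intermediate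
25 | diisopinocampheylborinate of 26 | C=C[C@@H](C)[C@H](OB([C@@H]1C[C@@H]2C[C@H]([C@H]1C)C2(C)C)[C@@H]1C[C@@H]2C[C@H]([C@H]1C)C2(C)C)CC/C(C)=C/COC(C)=O | intermediate
26 | (2E,6R,7R)-6-hydroxy-3,7-dimethylnona-2,8-dien-1-yl acetate | C=C[C@@H](C)[C@H](O)CC/C(C)=C/COC(C)=O | intermediate
27 | (2E,6R,7R)-6-(methanesulfonyloxy)-3,7-dimethylnona-2,8-dien-1-yl acetate | C=C[C@@H](C)[C@H](OS(C)(=O)=O)CC/C(C)=C/COC(C)=O | intermediate
28 | (3R,4R,7E)-9-hydroxy-3,7-dimethylnona-1,7-dien-4-yl methanesulfonate | C=C[C@@H](C)[C@H](OS(C)(=O)=O)CC/C(C)=C/CO | intermediate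
29 | (2S,3S)-epoxy alcohol mesylate | C=C[C@@H](C)[C@H](OS(C)(=O)=O)CC[C@]1(C)O[C@H]1CO | intermediate
30 | (3R,4R,7R,8S)-7-hydroperoxy-8,9-dihydroxy-3,7-dimethylnon-1-en-4-yl methanesulfonate | C=C[C@@H](C)[C@H](OS(C)(=O)=O)CC[C@@](C)(OO)[C@@H](O)CO | intermediate
31 | (1S)-1-{(3R,6S)-6-[(2R)-but-3-en-2-yl]-3-methyl-1,2-dioxan-3-yl}ethane-1,2-diol | C=C[C@@H](C)[C@@H]1CC[C@](C)([C@@H](O)CO)OO1 | intermediate
32 | ozonide of the vinyl group of 31 | C1OC(OO1)[C@@H](C)[C@@H]2CC[C@](C)([C@@H](O)CO)OO2 | intermediate
33 | dioxanyl propanal diol | O=C[C@@H](C)[C@@H]1CC[C@](C)([C@@H](O)CO)OO1 | intermediate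
34 | dioxanyl propanoic acid diol | OC(=O)[C@@H](C)[C@@H]1CC[C@](C)([C@@H](O)CO)OO1 | intermediate
35 | dioxanyl methyl propanoate diol | COC(=O)[C@@H](C)[C@@H]1CC[C@](C)([C@@H](O)CO)OO1 | intermediate
36 | methyl (2S)-2-[(3S,6R)-6-formyl-6-methyl-1,2-dioxan-3-yl]propanoate | COC(=O)[C@@H](C)[C@@H]1CC[C@](C)(C=O)OO1 | intermediate
37 | ent-drimenylidenetriphenylphosphorane | C([C@@H]1C(C)=CC[C@@H]2C(C)(C)CCC[C@@]12C)=P(c1ccccc1)(c1ccccc1)c1ccccc1 | intermediate
38 | (Z)-C7'=C11 alkene | COC(=O)[C@@H](C)[C@@H]1CC[C@](C)(/C=C\[C@@H]2C(C)=CC[C@@H]3C(C)(C)CCC[C@@]23C)OO1 | intermediate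
39 | CNP0124238.1 | COC(=O)[C@@H](C)[C@@H]1CC[C@](C)(CC[C@@H]2C(C)=CC[C@@H]3C(C)(C)CCC[C@@]23C)OO1 | target

Total step count: 25. Longest linear sequence: 14 (steps 1–12, 24, 25).

Steps most likely to fail

Step 2. The cationic catalyst may oligomerise the acid-sensitive diene faster than the methyl-bearing C=C bond of the quinone reacts, or facial discrimination may be poor. The fallback runs from 4 and 5 back to 11 and moves the source of absolute configuration from the cycloaddition to an enzyme. Cycloaddition promoted by BF3·OEt2 gives the racemic cis adduct F1. The operations of steps 3 and 4 then give the racemic trans enedione F2 and the racemic dione F3. An NADPH-dependent ketoreductase (alcohol dehydrogenase class, cofactor recycled by glucose dehydrogenase), screened for this substrate, reduces the C6 carbonyl of the (10R) enantiomer only, to the 6-carbinol F4. It leaves the antipodal dione F5, which is removed by chromatography. 1,1'-Thiocarbonyldiimidazole gives the imidazolylthiocarbonate F6, and Bu3SnH/AIBN (Barton–McCombie deoxygenation) gives 11, so steps 5 and 6 are replaced as well.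

Step 3. The cis/trans equilibrium may lie too close to parity, or re-equilibration may occur in the acidic steps that follow. The fallback runs from 6 back to 12 and sets C5 anew by hydrogenation instead of by equilibration.
- H2/PtO2/AcOH on 6 gives the cis-fused saturated dione F7, with the gem-dimethyl group unmasked.
- 2-Iodoxybenzoic acid restores the enedione F8, in which C5–H is the only enolisable position of the C6 ketone.
- KN(SiMe3)2/PhNTf2 therefore gives the dienyl triflate F9.
- Pd(OAc)2/PPh3/HCO2H/Et3N removes the triflate, and with it the C6 oxygen, to give the 5,7-dien-9-one F10.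
- H2 over Pd/C adds to the face opposite the C10 methyl and the axial C4 methyl to give 12.

Step 19. Displacement at the branched secondary carbon may lose to elimination towards the conjugated diene, or the β-hydroxy hydroperoxide may fragment under base. The fallback runs from 28 back to 31 and reverses the order of the two C–O bond formations, so that ring closure is acid-catalysed. 2-Methoxyprop-2-yl hydroperoxide with CsOH·H2O in DMF displaces the mesylate with inversion to give the peroxyketal allylic alcohol F11. The epoxidation of step 17 gives the epoxy peroxyketal F12. Aqueous AcOH frees the hydroperoxy epoxide F13. Camphorsulfonic acid in CH2Cl2 closes the ring by 6-exo opening of the oxirane at the tertiary C6' with inversion, giving 31 with the same configuration at every centre.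

Further compounds
F1 | step 2 | racemic cis adduct | O=C1C(C)=CC(=O)[C@H]2C3(CC3)C=CC[C@@]12C.O=C1C(C)=CC(=O)[C@@H]2C3(CC3)C=CC[C@]12C
F2 | step 2 | racemic trans enedione | O=C1C(C)=CC(=O)[C@@H]2C3(CC3)C=CC[C@@]12C.O=C1C(C)=CC(=O)[C@H]2C3(CC3)C=CC[C@]12C
F3 | step 2 | racemic trans dione | O=C1[C@@H](C)CC(=O)[C@@H]2C3(CC3)C=CC[C@@]12C.O=C1[C@H](C)CC(=O)[C@H]2C3(CC3)C=CC[C@]12C
F4 | step 2 | 6-carbinol (equatorial OH) of the (10R) series | O=C1[C@@H](C)C[C@@H](O)[C@@H]2C3(CC3)C=CC[C@@]12C
F5 | step 2 | antipodal dione (ent-8) | O=C1[C@H](C)CC(=O)[C@H]2C3(CC3)C=CC[C@]12C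
F6 | step 2 | O-(imidazol-1-ylthiocarbonyl) derivative of F4 | O=C1[C@@H](C)C[C@@H](OC(=S)n3ccnc3)[C@@H]2C3(CC3)C=CC[C@@]12C
F7 | step 3 | cis-fused 4,4,8,10-tetramethyldecalin-6,9-dione (C8 epimers) | O=C1C(C)CC(=O)[C@H]2C(C)(C)CCC[C@@]12C
F8 | step 3 | cis-fused 4,4,8,10-tetramethyl-7-ene-6,9-dione | O=C1C(C)=CC(=O)[C@H]2C(C)(C)CCC[C@@]12C
F9 | step 3 | 6-triflyloxy-5,7-dien-9-one | O=C1C(C)=CC(OS(=O)(=O)C(F)(F)F)=C2C(C)(C)CCC[C@@]12C
F10 | step 3 | (10R)-4,4,8,10-tetramethyl-5,7-dien-9-one | O=C1C(C)=CC=C2C(C)(C)CCC[C@@]12C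
F11 | step 19 | peroxyketal allylic alcohol | C=C[C@@H](C)[C@@H](OOC(C)(C)OC)CC/C(C)=C/CO
F12 | step 19 | epoxy peroxyketal | C=C[C@@H](C)[C@@H](OOC(C)(C)OC)CC[C@]1(C)O[C@H]1CO
F13 | step 19 | hydroperoxy epoxide | C=C[C@@H](C)[C@@H](OO)CC[C@]1(C)O[C@H]1CO
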